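# Proposed synthesis of CNP0169501.0 by late oxidative furan closure of a 2-hydroxystilbene

## Analysis of the target

The target is a 2-arylbenzofuran, C25H28O5. Ring A (C3a, C4, C5, C6, C7, C7a) is fused to the furan ring (O1, C2, C3, C3a, C7a), and C2 carries ring B (C1' to C6'). Ring A is a phloroglucinol nucleus: free hydroxyls sit on C4 and C6, the third oxygen is O1, and C7 carries a 1,1-dimethylallyl (2-methylbut-3-en-2-yl) group whose quaternary carbon is wedged between C6–OH and O1. Ring B is 1,2,3,5-tetrasubstituted, with a prenyl group on C2' next to the biaryl bond, a methyl ether on C3' and a free hydroxyl on C5'; both oxygens are meta to C1'. There is no stereocentre and no stereogenic double bond, so the problem is one of regiochemistry and functional group tolerance. The sensitive groups are the two isolated alkenes, the electron-rich and air-sensitive triphenol, and the nucleophilic C3–H of the furan; under acid the vinyl group on C7 closes onto C6–OH to give a trimethyldihydrofuran. The difficulty is to place two different C5 units on crowded positions of two different electron-rich rings, to tell the two meta oxygens of ring B apart, and to finish without hydrogenolysis, strong acid or strong electrophiles. The strategy rests on the furan ring: O1–C2–C3–C3a–C7a is the dehydro form of an ortho-hydroxystilbene, so the O1–C2 bond can be made last, by oxidation, on an open stilbene that already carries both C5 side chains.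

## Retrosynthetic reasoning

**17 from 16.** The phenols at C4, C6 and C5' of the target 17 are unmasked last by cutting the three O–Si bonds of the tris(triisopropylsilyl) ether 16. Silyl ethers are chosen because a fluoride source removes them without acid (which would close the C7 side chain onto C6–OH), without hydrogen (two alkenes) and without Lewis acid (the C3' methyl ether must stay). The bulky silyl groups also work earlier in the route: they steer the metalation of ring B and shield C5 of ring A during the oxidation.

**16 from 15.** The O1–C2 bond is cut, which opens the furan to the (E)-2-hydroxystilbene 15. The cut is made here because it is the one ring bond that needs no carbon–carbon chemistry in the presence of both side chains, and because 15 has a single free hydroxyl, exactly the future O1. The forward reaction must take two hydrogens from the hydroxystyrene unit with a trivalent iodine oxidant, bond O1 to the stilbene carbon that bears ring B, and leave the prenyl and vinyl alkenes alone.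

**15 from 7 and 14.** The C2=C3 double bond is cut into the salicylaldehyde 7, whose formyl carbon becomes C3, and the benzylic phosphonate 14, whose methylene carbon becomes C2. This makes the route convergent: each ring is finished on its own, and the olefination joins them with E geometry. It has to tolerate the free, hindered ortho phenol of 7.

**7 from 6.** The bond between the formyl carbon and the ring (the future C3–C3a) is cut. In the phenol 6 only one carbon ortho to the hydroxyl is free, so a one-carbon electrophile delivered through the magnesium phenoxide can go only there; the para carbon between the two silyloxy groups is not reached.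

**6 from 4 through 5.** The bond from C7 to the quaternary carbon is traced back by a retro-[3,3] shift to the O–CH2 bond of the aryl prenyl ether 4. The allyl inversion of the forward rearrangement is what turns a linear prenyl group on oxygen into the branched 1,1-dimethylallyl group on carbon. Ether 4 is symmetric, so both ortho carbons give the same dienone 5, and the oxygen freed in 6 is the one that later directs the formylation and becomes O1.

**4 from 2 and 3, and 2 from 1.** The ether C–O bond is cut to the phenol 2 and prenyl bromide 3; 2 is the bis-silyl ether of phloroglucinol 1. The symmetry of 1 makes the statistical double silylation the only selectivity question.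

**14 from 13 and 13 from 12.** The C–P bond and then the C–Br bond are cut back to the benzylic alcohol 12. Both ring oxygens are meta to the benzylic carbon, so the bromide 13 is not prone to ionise and behaves as a plain benzylic electrophile.

**12 from 10 and 3 through 11, 10 from 9, 9 from 8.** The C2'–CH2 bond of the prenyl group is cut to the aryllithium 11 and prenyl bromide 3. Species 11 comes from the benzylic alcohol 10 by removal of the one ring proton that lies between two coordinating groups, the alkoxide arm and the methyl ether. The silyl ether on the third oxygen does not coordinate and blocks its two neighbours. Alcohol 10 comes from 3-hydroxy-5-methoxybenzaldehyde 8, which already holds the methyl ether and the free hydroxyl in the right meta relationship, by silylation to 9 and reduction.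

## Alternatives that were turned down

**Alternative 1: ring B grown on a finished benzofuran and aromatised late.**
- Disconnection: the C1'–C2' and C3'–C4' bonds of ring B are cut, leading back to the benzofuran-2-yl enone A2 and a malonic diester.
- Forward key step: the malonate anion adds to the enone carbon that becomes C1', the methyl ketone enolate closes on one ester group, and saponification with decarboxylation gives the symmetric dione A1.
- For it: the oxygen pattern of ring B comes from carbonyl chemistry, no organolithium is needed, and the Michael–Claisen–decarboxylation sequence is among the most dependable ring constructions. On the reliability of the key step alone it is stronger than an oxidation of an electron-rich phenol.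
- Against it: all the hard work is postponed. A1 must be desymmetrised into one methyl ether and one free hydroxyl. It must be prenylated at a methylene carbon flanked by one carbonyl only and next to the benzofuranyl carbon, not at the doubly activated carbon between the carbonyls, which has to stay unsubstituted. It must then be dehydrogenated to the arene in the presence of two isolated alkenes and an electron-rich benzofuran. The methoxymethyl ethers need acid for removal, which endangers the C7 side chain next to C6–OH. A2 also presupposes a benzofuran that already carries the 1,1-dimethylallyl group, so the furan problem is not solved by this step.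
- Comparison: the endgame after A1 is clearly longer than the three steps that follow the olefination here. The chosen strategy gives up some reliability in one step and in return brings ring B in aromatic, fully substituted and convergent.

**Alternative 2: ring contraction of a flavanone.**
- Disconnection: the C3–C3a bond is made by a 1,2-shift of ring A, with the flavanone A4 as precursor.
- Forward key step: a trivalent iodine oxidant with strong protic acid in an orthoformate attacks the enol ether of A4 at its alpha carbon, ring A migrates from the carbonyl carbon to that carbon, and the pyranone contracts to the trans dihydrobenzofuran ester A3.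
- For it: A4 is reached by aldol condensation and oxa-Michael closure, so the two halves are joined straight from a ring B aldehyde. That saves the reduction, bromination and phosphonate steps of ring B, and on this point the alternative is stronger.
- Against it: the oxidant acts in a strongly acidic medium, where acid-activated trivalent iodine attacks isolated alkenes, and A4 carries five of them. The shift of ring B from C2 to C3 (isoflavone formation) competes with the contraction and is favoured by an electron-rich ring B. A3 has one carbon too many and is at the dihydro level, so saponification, loss of the carboxyl carbon with dehydrogenation and removal of three allyl ethers must follow.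
- Comparison: the chosen strategy uses the same kind of oxidant under neutral conditions, builds no carbon that must be excised, and reaches the furan oxidation level in the ring-closing step itself.

**Alternative 3: ring A annulated onto a 2-arylfuran through an acylketene.**
- Disconnection: the C3a–C4 bond is cut, with the acyl Meldrum's acid A6 as precursor.
- Forward key step: heating A6 fragments the dioxanedione ring to an acylketene, whose ketene carbon bonds to the furan beta carbon; tautomerisation gives the 4,6-dihydroxybenzofuran A5 with the 1,1-dimethylallyl group already on C7.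
- For it: the quaternary carbon is set on an sp3 carbon by enolate chemistry before ring A exists, which is regiochemically unambiguous. On this point it is stronger than the aromatic Claisen rearrangement of 4. Only one protecting group is needed, and the substitution pattern of ring A is fixed by construction.
- Against it: the closure asks the less nucleophilic beta carbon of a furan to attack an indiscriminate electrophile at high temperature. The free hydroxyls of A5 can capture further acylketene. A5 is generated hot with C6–OH next to the vinyl group. A6 still needs the same prenylated ring B building block, attached to a furan by cross-coupling.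
- Comparison: there is no gain in step count, and the key step leans on weaker precedent for this substitution. The chosen strategy closes the ring at room temperature by a known reaction type and pays for it with the less certain aromatic Claisen rearrangement, for which a fallback is given below.

Key step: step 11

## Route

Remark on the chemistry: the target has no stereocentre; dienone 5 is a racemic transient whose single stereocentre is lost on enolisation, and commercial phloroglucinol is dried before use.

Step 1
Reactants: 1 phloroglucinol
Product: 2 3,5-bis(triisopropylsilyloxy)phenol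
Conditions: TIPSCl (2.0 equiv), imidazole, DMF, 0 °C→rt
Reagents that add atoms: triisopropylsilyl chloride (TIPSCl), CC(C)[Si](Cl)(C(C)C)C(C)C
Why: Imidazole-promoted O-silylation of a threefold symmetric triol; two equivalents should give the bis-ether as the main fraction, separable from mono- and tris-ether, which can be recycled.

Step 2
Reactants: 2 3,5-bis(triisopropylsilyloxy)phenol; 3 prenyl bromide (1-bromo-3-methylbut-2-ene)
Product: 4 1-(3-methylbut-2-en-1-yloxy)-3,5-bis(triisopropylsilyloxy)benzene
Conditions: K2CO3, acetone, reflux
Reagents that add atoms: none
Why: Williamson ether synthesis; the potassium phenoxide in acetone should alkylate at oxygen by SN2 at the primary allylic bromide, ring alkylation being held back by the bulky silyloxy groups next to every ring carbon, and aryl triisopropylsilyl ethers withstand carbonate.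

Step 3
Reactants: 4 1-(3-methylbut-2-en-1-yloxy)-3,5-bis(triisopropylsilyloxy)benzene
Product: 6 2-(2-methylbut-3-en-2-yl)-3,5-bis(triisopropylsilyloxy)phenol, via ortho-dienone 5 (not isolated)
Conditions: PhNEt2, 170–185 °C, sealed tube, Ar
Reagents that add atoms: none
Why: Aromatic Claisen rearrangement; the [3,3] shift inverts the allyl unit, so the O-prenyl group arrives on either of the two equivalent ortho carbons as the 1,1-dimethylallyl group, and dienone 5 should enolise in the basic amine faster than it can shift the group on to C4, which lies between two bulky silyloxy groups.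

Step 4
Reactants: 6 2-(2-methylbut-3-en-2-yl)-3,5-bis(triisopropylsilyloxy)phenol
Product: 7 2-hydroxy-3-(2-methylbut-3-en-2-yl)-4,6-bis(triisopropylsilyloxy)benzaldehyde
Conditions: MgCl2, Et3N, (CH2O)n, THF, reflux; then cold 1 M HCl
Reagents that add atoms: paraformaldehyde (formaldehyde), C=O
Why: Magnesium-mediated ortho-formylation (Casnati–Skattebøl); the magnesium phenoxide delivers formaldehyde to the only free ortho carbon and a second formaldehyde takes up hydride, so the para carbon is not touched, and ortho-tert-alkyl phenols are good substrates for this reaction.

Step 5
Reactants: 8 3-hydroxy-5-methoxybenzaldehyde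
Product: 9 3-methoxy-5-(triisopropylsilyloxy)benzaldehyde
Conditions: TIPSCl, imidazole, DMF, rt
Reagents that add atoms: triisopropylsilyl chloride (TIPSCl), CC(C)[Si](Cl)(C(C)C)C(C)C
Why: Phenol silylation; the triisopropylsilyl ether is chosen because it survives alkyllithium reagents, does not coordinate lithium and shields both ring positions next to it.

Step 6
Reactants: 9 3-methoxy-5-(triisopropylsilyloxy)benzaldehyde
Product: 10 [3-methoxy-5-(triisopropylsilyloxy)phenyl]methanol
Conditions: NaBH4, MeOH, 0 °C
Reagents that add atoms: none
Why: Borohydride reduction of an aryl aldehyde; the hindered aryl silyl ether should survive the short exposure to methanolic borohydride at 0 °C.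

Step 7
Reactants: 10 [3-methoxy-5-(triisopropylsilyloxy)phenyl]methanol; 3 prenyl bromide (1-bromo-3-methylbut-2-ene)
Product: 12 [3-methoxy-2-(3-methylbut-2-en-1-yl)-5-(triisopropylsilyloxy)phenyl]methanol, via dilithio species 11 (not isolated)
Conditions: n-BuLi (2.3 equiv), TMEDA, Et2O, 0 °C→rt; then CuBr·SMe2 (10 mol %), 3, THF, −78→0 °C; aq NH4Cl
Reagents that add atoms: none
Why: Directed ortho-metalation followed by copper-catalysed allylation; after alkoxide formation the second equivalent of base should remove the proton at C2, the only one flanked by two coordinating groups (CH2OLi and OMe), while C4 and C6 are blocked by the silyl ether, and the aryl–copper species couples with prenyl bromide at its primary carbon to give the linear prenyl group.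

Step 8
Reactants: 12 [3-methoxy-2-(3-methylbut-2-en-1-yl)-5-(triisopropylsilyloxy)phenyl]methanol
Product: 13 1-(bromomethyl)-3-methoxy-2-(3-methylbut-2-en-1-yl)-5-(triisopropylsilyloxy)benzene
Conditions: CBr4, PPh3, CH2Cl2, 0 °C
Reagents that add atoms: carbon tetrabromide, BrC(Br)(Br)Br
Why: Appel bromination under neutral conditions, so no HBr adds to the prenyl alkene; both ring oxygens are meta to the benzylic carbon, so the bromide should not ionise towards the neighbouring alkene.

Step 9
Reactants: 13 1-(bromomethyl)-3-methoxy-2-(3-methylbut-2-en-1-yl)-5-(triisopropylsilyloxy)benzene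
Product: 14 diethyl {[3-methoxy-2-(3-methylbut-2-en-1-yl)-5-(triisopropylsilyloxy)phenyl]methyl}phosphonate
Conditions: P(OEt)3 (neat), 130 °C
Reagents that add atoms: triethyl phosphite, CCOP(OCC)OCC
Why: Michaelis–Arbuzov reaction of a primary benzylic bromide; bromoethane distils off and the silyl ether and prenyl group are inert to neutral phosphite at this temperature.

Step 10
Reactants: 7 2-hydroxy-3-(2-methylbut-3-en-2-yl)-4,6-bis(triisopropylsilyloxy)benzaldehyde; 14 diethyl {[3-methoxy-2-(3-methylbut-2-en-1-yl)-5-(triisopropylsilyloxy)phenyl]methyl}phosphonate
Product: 15 (E)-2-{2-[3-methoxy-2-(3-methylbut-2-en-1-yl)-5-(triisopropylsilyloxy)phenyl]ethenyl}-6-(2-methylbut-3-en-2-yl)-3,5-bis(triisopropylsilyloxy)phenol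
Conditions: 14, KN(SiMe3)2 (2.4 equiv), THF, 0 °C; then 7, 0→45 °C; aq NH4Cl
Reagents that add atoms: none
Why: Horner–Wadsworth–Emmons olefination; one equivalent of base holds the phenol as its potassium salt, the non-stabilised and therefore reactive benzylic phosphonate anion adds to the deactivated aldehyde, and loss of diethyl phosphate should give the E-stilbene; the silyl ethers are meta to the phenoxide and cannot migrate to it.

Step 11
Reactants: 15 (E)-2-{2-[3-methoxy-2-(3-methylbut-2-en-1-yl)-5-(triisopropylsilyloxy)phenyl]ethenyl}-6-(2-methylbut-3-en-2-yl)-3,5-bis(triisopropylsilyloxy)phenol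
Product: 16 2-[3-methoxy-2-(3-methylbut-2-en-1-yl)-5-(triisopropylsilyloxy)phenyl]-7-(2-methylbut-3-en-2-yl)-4,6-bis(triisopropylsilyloxy)-1-benzofuran
Conditions: PhI(OAc)2 (1.2 equiv), MeCN–CH2Cl2, 0 °C→rt, Ar
Reagents that add atoms: none
Why: The step relies on the known oxidative cyclisation of 2-hydroxystilbenes to 2-arylbenzofurans with PhI(OAc)2, a trivalent iodine oxidant. The single free phenol should exchange for acetate at iodine; loss of iodobenzene, a two-electron oxidation, is assisted by the styryl arm, so the positive charge of the oxidised hydroxystyrene appears on the stilbene carbon that bears ring B, in an ortho-quinone methide type cation. O1 bonds to this carbon and loss of the proton on C2 gives the aromatic furan, with two molecules of acetic acid as the other products. This polarity is matched to the substrate, because the donors of ring A push the charge to exactly the carbon that O1 has to reach; a path in which iodine first activates the double bond and the phenol adds anti would end in the same product after loss of iodobenzene and acetic acid. The furan ring is closed in a formally 5-endo-trig mode (O1 onto C2 of the C2=C3 bond), which is feasible because the closing species is an oxidised, cationic 1-oxapentadienyl system and not a neutral alkene. No stereocentre is formed and the alkene geometry is lost in the aromatic ring. The step needs chemoselectivity for the hydroxystilbene over the prenyl and vinyl alkenes, and for O1 over capture of the cation at C5: the isolated alkenes are not attacked by PhI(OAc)2 without acid activation, only one hydroxyl is free, and C5 lies between two bulky silyloxy groups in a medium that holds no nucleophile stronger than acetate.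

Step 12
Reactants: 16 2-[3-methoxy-2-(3-methylbut-2-en-1-yl)-5-(triisopropylsilyloxy)phenyl]-7-(2-methylbut-3-en-2-yl)-4,6-bis(triisopropylsilyloxy)-1-benzofuran
Product: 17 2-[5-hydroxy-3-methoxy-2-(3-methylbut-2-en-1-yl)phenyl]-7-(2-methylbut-3-en-2-yl)-1-benzofuran-4,6-diol (CNP0169501.0)
Conditions: Bu4NF, AcOH, THF, 0 °C→rt, Ar
Reagents that add atoms: none
Why: Fluoride-induced cleavage of three aryl silyl ethers, driven by the Si–F bond; acetic acid buffers the phenoxides so that the triphenol is not left as an air-sensitive anion, and the medium is far too weakly acidic to close the C7 side chain onto C6–OH.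

## Compound list

1 | phloroglucinol (benzene-1,3,5-triol) | Oc1cc(O)cc(O)c1 | starting material
2 | 3,5-bis(triisopropylsilyloxy)phenol | Oc1cc(O[Si](C(C)C)(C(C)C)C(C)C)cc(O[Si](C(C)C)(C(C)C)C(C)C)c1 | intermediate
3 | prenyl bromide (1-bromo-3-methylbut-2-ene) | CC(C)=CCBr | starting material
4 | 1-(3-methylbut-2-en-1-yloxy)-3,5-bis(triisopropylsilyloxy)benzene | CC(C)=CCOc1cc(O[Si](C(C)C)(C(C)C)C(C)C)cc(O[Si](C(C)C)(C(C)C)C(C)C)c1 | intermediate
5 | 6-(2-methylbut-3-en-2-yl)-3,5-bis(triisopropylsilyloxy)cyclohexa-2,4-dien-1-one (racemic, not isolated) | C=CC(C)(C)C1C(=O)C=C(O[Si](C(C)C)(C(C)C)C(C)C)C=C1O[Si](C(C)C)(C(C)C)C(C)C | intermediate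
6 | 2-(2-methylbut-3-en-2-yl)-3,5-bis(triisopropylsilyloxy)phenol | C=CC(C)(C)c1c(O)cc(O[Si](C(C)C)(C(C)C)C(C)C)cc1O[Si](C(C)C)(C(C)C)C(C)C | intermediate
7 | 2-hydroxy-3-(2-methylbut-3-en-2-yl)-4,6-bis(triisopropylsilyloxy)benzaldehyde | C=CC(C)(C)c1c(O)c(C=O)c(O[Si](C(C)C)(C(C)C)C(C)C)cc1O[Si](C(C)C)(C(C)C)C(C)C | intermediate
8 | 3-hydroxy-5-methoxybenzaldehyde | COc1cc(O)cc(C=O)c1 | starting material
9 | 3-methoxy-5-(triisopropylsilyloxy)benzaldehyde | COc1cc(O[Si](C(C)C)(C(C)C)C(C)C)cc(C=O)c1 | intermediate
10 | [3-methoxy-5-(triisopropylsilyloxy)phenyl]methanol | COc1cc(O[Si](C(C)C)(C(C)C)C(C)C)cc(CO)c1 | intermediate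
11 | lithium [2-lithio-3-methoxy-5-(triisopropylsilyloxy)phenyl]methanolate (not isolated) | [Li]OCc1cc(O[Si](C(C)C)(C(C)C)C(C)C)cc(OC)c1[Li] | intermediate
12 | [3-methoxy-2-(3-methylbut-2-en-1-yl)-5-(triisopropylsilyloxy)phenyl]methanol | CC(C)=CCc1c(CO)cc(O[Si](C(C)C)(C(C)C)C(C)C)cc1OC | intermediate
13 | 1-(bromomethyl)-3-methoxy-2-(3-methylbut-2-en-1-yl)-5-(triisopropylsilyloxy)benzene | CC(C)=CCc1c(CBr)cc(O[Si](C(C)C)(C(C)C)C(C)C)cc1OC | intermediate
14 | diethyl {[3-methoxy-2-(3-methylbut-2-en-1-yl)-5-(triisopropylsilyloxy)phenyl]methyl}phosphonate | CCOP(=O)(Cc1cc(O[Si](C(C)C)(C(C)C)C(C)C)cc(OC)c1CC=C(C)C)OCC | intermediate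
15 | (E)-2-{2-[3-methoxy-2-(3-methylbut-2-en-1-yl)-5-(triisopropylsilyloxy)phenyl]ethenyl}-6-(2-methylbut-3-en-2-yl)-3,5-bis(triisopropylsilyloxy)phenol | C=CC(C)(C)c1c(O[Si](C(C)C)(C(C)C)C(C)C)cc(O[Si](C(C)C)(C(C)C)C(C)C)c(/C=C/c2cc(O[Si](C(C)C)(C(C)C)C(C)C)cc(OC)c2CC=C(C)C)c1O | intermediate
16 | 2-[3-methoxy-2-(3-methylbut-2-en-1-yl)-5-(triisopropylsilyloxy)phenyl]-7-(2-methylbut-3-en-2-yl)-4,6-bis(triisopropylsilyloxy)-1-benzofuran | C=CC(C)(C)c1c(O[Si](C(C)C)(C(C)C)C(C)C)cc(O[Si](C(C)C)(C(C)C)C(C)C)c2cc(-c3cc(O[Si](C(C)C)(C(C)C)C(C)C)cc(OC)c3CC=C(C)C)oc12 | intermediate
17 | 2-[5-hydroxy-3-methoxy-2-(3-methylbut-2-en-1-yl)phenyl]-7-(2-methylbut-3-en-2-yl)-1-benzofuran-4,6-diol (CNP0169501.0) | C=CC(C)(C)c1c(O)cc(O)c2cc(-c3cc(O)cc(OC)c3CC=C(C)C)oc12 | target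

## Step count and least certain steps

Total step count: 12. Longest linear sequence: 8 steps (8 → 9 → 10 → 12 → 13 → 14 → 15 → 16 → 17, steps 5 to 12); the ring A branch (steps 1 to 4) joins at step 10.

**Step 11 (key step).** The most likely failure is over-oxidation of ring A. Ring A is a doubly silylated phloroglucinol, and the cation formed on oxidation is also delocalised to C5, para to O1. Capture there by acetate or adventitious water would lead to quinoid products, and a slow closure would give the oxidant time to attack the isolated alkenes. The fallback avoids any oxidant and makes the C2–C3 bond last instead of O1–C2. It sets out from 7 and 13: the phenol of 7 is alkylated with 13 (K2CO3, DMF) to give the benzyl ether 2-{[3-methoxy-2-(3-methylbut-2-en-1-yl)-5-(triisopropylsilyloxy)phenyl]methoxy}-3-(2-methylbut-3-en-2-yl)-4,6-bis(triisopropylsilyloxy)benzaldehyde F1. Treatment with the phosphazene base P4-t-Bu in warm toluene should deprotonate the benzylic ether carbon, which adds to the formyl group, and loss of water gives the benzofuran. This base-induced cyclisation of 2-(benzyloxy)benzaldehydes is known, and it comes back to the route at 16.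

**Step 3.** The likely failure is onward reaction at the rearrangement temperature. Dienone 5 may shift the group on to C4 before it enolises (para migration, giving a linear prenyl group), and the free, electron-rich ortho-(1,1-dimethylallyl)phenol may undergo abnormal Claisen rearrangement or ring closure of its hydroxyl onto the vinyl group. The fallback changes the order so that the phenol released is tied up at once. It sets out from 2, which is formylated as in step 4 (MgCl2, Et3N, paraformaldehyde) to 2-hydroxy-4,6-bis(triisopropylsilyloxy)benzaldehyde F2. F2 is alkylated with 3 (K2CO3, DMF) to 2-(3-methylbut-2-en-1-yloxy)-4,6-bis(triisopropylsilyloxy)benzaldehyde F3, and F3 is rearranged in PhNEt2. Here the ether oxygen has one free ortho carbon only, the proton of the dienone is more acidic because the ketone is conjugated with the formyl group, and the new phenol is held in a hydrogen bond to the formyl oxygen. The fallback comes back to the route at 7.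

**Step 7.** The likely failure is metalation at the wrong ring position or incomplete metalation, because the alkoxide arm is only a moderate director; migration of the silyl group from oxygen to a lithiated neighbouring carbon and SN2' coupling of the prenyl group are lesser risks. The fallback fixes the site of the metal by a halogen. It sets out from 10, which is brominated with NBS in MeCN at 0 °C, expected at C2, which is para to the silyloxy group and not shielded by it, to give [2-bromo-3-methoxy-5-(triisopropylsilyloxy)phenyl]methanol F4. Two equivalents of n-BuLi at −78 °C then deprotonate the hydroxyl and exchange bromine for lithium. This comes back to the route at 11, which is allylated as in step 7 to 12.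

**Step 10.** The likely failure is sluggish addition to the aldehyde, which is deactivated as its phenoxide and flanked by two ortho substituents, so the phosphonate anion may decompose before it adds. The fallback removes the phenoxide during the olefination. It sets out from 7, which is alkylated with allyl bromide (K2CO3, DMF) to 2-(allyloxy)-3-(2-methylbut-3-en-2-yl)-4,6-bis(triisopropylsilyloxy)benzaldehyde F5. Olefination with 14 and one equivalent of KN(SiMe3)2 gives the allyl ether of 15, (E)-1-(allyloxy)-2-{2-[3-methoxy-2-(3-methylbut-2-en-1-yl)-5-(triisopropylsilyloxy)phenyl]ethenyl}-6-(2-methylbut-3-en-2-yl)-3,5-bis(triisopropylsilyloxy)benzene F6. The allyl ether is removed with catalytic Pd(PPh3)4 and morpholine in THF at room temperature, conditions that touch neither the silyl ethers nor the C-bound prenyl and 1,1-dimethylallyl groups, and the route is rejoined at 15.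

## Further compounds

F1 | step 11 | 2-{[3-methoxy-2-(3-methylbut-2-en-1-yl)-5-(triisopropylsilyloxy)phenyl]methoxy}-3-(2-methylbut-3-en-2-yl)-4,6-bis(triisopropylsilyloxy)benzaldehyde | C=CC(C)(C)c1c(OCc2cc(O[Si](C(C)C)(C(C)C)C(C)C)cc(OC)c2CC=C(C)C)c(C=O)c(O[Si](C(C)C)(C(C)C)C(C)C)cc1O[Si](C(C)C)(C(C)C)C(C)C
F2 | step 3 | 2-hydroxy-4,6-bis(triisopropylsilyloxy)benzaldehyde | O=Cc1c(O)cc(O[Si](C(C)C)(C(C)C)C(C)C)cc1O[Si](C(C)C)(C(C)C)C(C)C
F3 | step 3 | 2-(3-methylbut-2-en-1-yloxy)-4,6-bis(triisopropylsilyloxy)benzaldehyde | CC(C)=CCOc1cc(O[Si](C(C)C)(C(C)C)C(C)C)cc(O[Si](C(C)C)(C(C)C)C(C)C)c1C=O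
F4 | step 7 | [2-bromo-3-methoxy-5-(triisopropylsilyloxy)phenyl]methanol | COc1cc(O[Si](C(C)C)(C(C)C)C(C)C)cc(CO)c1Br
F5 | step 10 | 2-(allyloxy)-3-(2-methylbut-3-en-2-yl)-4,6-bis(triisopropylsilyloxy)benzaldehyde | C=CCOc1c(C=O)c(O[Si](C(C)C)(C(C)C)C(C)C)cc(O[Si](C(C)C)(C(C)C)C(C)C)c1C(C)(C)C=C
F6 | step 10 | (E)-1-(allyloxy)-2-{2-[3-methoxy-2-(3-methylbut-2-en-1-yl)-5-(triisopropylsilyloxy)phenyl]ethenyl}-6-(2-methylbut-3-en-2-yl)-3,5-bis(triisopropylsilyloxy)benzene | C=CCOc1c(/C=C/c2cc(O[Si](C(C)C)(C(C)C)C(C)C)cc(OC)c2CC=C(C)C)c(O[Si](C(C)C)(C(C)C)C(C)C)cc(O[Si](C(C)C)(C(C)C)C(C)C)c1C(C)(C)C=C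
A1 | alternative 1 | 5-[4,6-bis(methoxymethoxy)-7-(2-methylbut-3-en-2-yl)-1-benzofuran-2-yl]cyclohexane-1,3-dione | O=C1CC(=O)CC(C1)c1cc2c(OCOC)cc(OCOC)c(C(C)(C)C=C)c2o1
A2 | alternative 1 | (E)-4-[4,6-bis(methoxymethoxy)-7-(2-methylbut-3-en-2-yl)-1-benzofuran-2-yl]but-3-en-2-one | CC(=O)/C=C/c1cc2c(OCOC)cc(OCOC)c(C(C)(C)C=C)c2o1
A3 | alternative 2 | methyl trans-4,6-bis(allyloxy)-2-[5-(allyloxy)-3-methoxy-2-(3-methylbut-2-en-1-yl)phenyl]-7-(2-methylbut-3-en-2-yl)-2,3-dihydro-1-benzofuran-3-carboxylate (racemic, relative configuration drawn) | COC(=O)[C@@H]1[C@@H](c2cc(OCC=C)cc(OC)c2CC=C(C)C)Oc2c(C(C)(C)C=C)c(OCC=C)cc(OCC=C)c21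
A4 | alternative 2 | 5,7-bis(allyloxy)-2-[5-(allyloxy)-3-methoxy-2-(3-methylbut-2-en-1-yl)phenyl]-8-(2-methylbut-3-en-2-yl)chroman-4-one (racemic) | O=C1CC(c2cc(OCC=C)cc(OC)c2CC=C(C)C)Oc2c(C(C)(C)C=C)c(OCC=C)cc(OCC=C)c21
A5 | alternative 3 | 5'-O-triisopropylsilyl ether of the target | C=CC(C)(C)c1c(O)cc(O)c2cc(-c3cc(O[Si](C(C)C)(C(C)C)C(C)C)cc(OC)c3CC=C(C)C)oc12
A6 | alternative 3 | 5-{1-hydroxy-2-[5-(3-methoxy-2-(3-methylbut-2-en-1-yl)-5-(triisopropylsilyloxy)phenyl)furan-2-yl]-3,3-dimethylpent-4-en-1-ylidene}-2,2-dimethyl-1,3-dioxane-4,6-dione (enol form of the acyl Meldrum's acid, racemic) | C=CC(C)(C)C(C(O)=C1C(=O)OC(C)(C)OC1=O)c1ccc(-c2cc(O[Si](C(C)C)(C(C)C)C(C)C)cc(OC)c2CC=C(C)C)o1
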